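The readings are calculated on assumed constants.

3 questions are put to these flasks; one amount read from the runs serves the winter comparison and the midnight share, and a start-up time read beside it serves the order.

common to all: catalyst 4.00 × 10⁻⁴ M

| flask | substrate | time |
|---|---|---|
| spring | 0.0800 M |  |
| winter | 0.0480 M |  |
| autumn | 0.160 M |  |
| midnight | 0.0800 M | 560 s |

- spring run (time / s: [product] / M): 11: 0.0023; 32: 0.0067; 62: 0.0166; 98: 0.0263; 140: 0.0368
- winter run (time / s: [product] / M): 11: 5 × 10⁻⁴; 32: 0.0039; 62: 0.0098; 98: 0.0144; 140: 0.0203
- autumn run (time / s: [product] / M): 11: 0.0017; 32: 0.0140; 62: 0.0338; 98: 0.0591; 140: 0.0858

(each reading ± 6 × 10⁻⁴ M)

- the power of [substrate] that the first rate follows, about the charge of the spring run; measure it at two percent of substrate made into product (one fixed amount of product, the same in the runs compared)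
- the winter run starts with 0.0320 M less of substrate than the spring run, and with no product. Compared where both hold the same amount of substrate, once fifteen percent of what the winter run was charged with has turned into product, is the winter run faster, slower or alike (within a tenth)?
- product in the midnight run at 560 s, as a share of the substrate charged

- Overall: substrate -> product, with catalyst as catalyst.
- Constant volume, constant temperature.
- An order is taken over about fifteen percent of the charge, up and down.

Start with the main step alone, substrate to product at constant catalyst. Rate over [substrate] should then be one constant in every run. Between the third and fifth readings, however, it is 0.00409 s⁻¹ in the winter run at a mean product of 0.0150 M, and 0.00665 s⁻¹ in the autumn run at 0.0598 M, higher than in the winter run.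

So a second step is added, and rate = [substrate](c + p[product]). The line through these two readings gives p = 0.0574 M⁻¹ s⁻¹ and c = 0.00322 s⁻¹. Their ratio, the seed, is 0.0561 M: the amount of product at which the product step matches the catalyst step.

With the main step alone, the midnight run reaches 83.5% at 560 s. With the second step, rate = p[substrate](seed + [product]), and the ratio (seed + [product])/[substrate] grows by the same factor in equal times, at the constant c + p × charge, here 0.00781 s⁻¹. That gives 97.0%.

The rest is a start-up: the first two autumn readings extrapolate to zero product at 8.10 s. Subtracting that time gives 96.8%, the share this reckoning commits to.

Both steps alone give order 1 at fixed product, whatever the seed, but the spring run needs 6.21 s at full rate to make that product, less than the start-up. The order therefore falls between 0.5 and 1.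

At equal substrate, the winter run holds 0.00720 M of product and the spring run 0.0320 M more, so the seed gives a rate ratio of 0.664: the winter run is slower.

The forecast gave 1.1, slower and 96%, noting that “Rate barely falls within a run”.

The simulation gives order 0.70, slower with a ratio of 0.72, and 97.3%.

    active catalyst + substrate → product + active catalyst (9.740 M⁻¹ s⁻¹)
    substrate + product → 2 product (0.04870 M⁻¹ s⁻¹)
    catalyst → active catalyst (0.08690 s⁻¹)

In the midnight run, catalyst became active catalyst with a time constant of 11.5 s, and active catalyst carried the main step while substrate and product ran the second step beside it. At 560 s that flask held 0.00219 M of substrate. The autumn run was charged with 2.85 seeds; the ratio rule with the start-up put half of its charge at 135 s, and the run stood there at 130 s.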